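## Retrosynthetic overview
- Endgame: the target comes from C15 desilylation, preceded by epoxidation of the Z C1=C10 alkene (oxirane, last ring), preceded by Mitsunobu angeloylation with inversion at C8.
- Key disconnection C7–C8: the β-carbon of a butenolide is made nucleophilic as an allylindium homoenolate equivalent (from a 3-(acetoxymethyl)butenolide, Pd(PPh3)4/InI). It adds to the C8 aldehyde, closes the ten-membered carbocycle (second ring) and creates C7, C8 and the exocyclic methylene in one step.
- C3–C4: ligand-controlled Nozaki–Hiyama–Kishi coupling of a (Z)-iodoalkenyl butenolide with a C3-aldehyde/C8-acetal fragment.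
- Butenolide (first ring): ring-closing metathesis of a 2-(acetoxymethyl)acrylate of a dienol made from acrolein and TBS propargyl ether. Asymmetric alkynylation sets C6, and trans-hydroalumination/iodination sets the 4Z alkene.
- C3–C2–C1=C10(C14)–C9–C8 unit: Birch reduction and selective ozonolysis of 4-methylanisole, where the ring origin fixes the 1(10)Z geometry.

**Notation.** C1–C15 are germacranolide locants of the target: C12 is the lactone C=O, C13 the exocyclic CH2, C14 the methyl on C10, C15 the CH2OH on C4. TBS = tert-butyldimethylsilyl.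

**Structure as read from the SMILES.** 4Z alkene (C3 cis to C6), cis-oxirane (C2 and C9 on the same side), and configuration 1R,3S,6R,7R,8R,10S. This corresponds to 3β-OAc, 8β-OAng, a trans-6α,12-lactone and H-7α.

**Assumption.** In steps 4 and 9 the ligand antipode named is taken as the one that gives the drawn configuration. If the sense is opposite, the mirror-image ligand is used.

## Route

Step 1
Reactants: 1 4-methylanisole
Product: 2 1-methoxy-4-methylcyclohexa-1,4-diene
Conditions: Li, liq. NH3, t-BuOH, THF, −78 to −33 °C
Reagents that add atoms: none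
Why: Birch reduction leaves both donor substituents (OMe, Me) on sp2 carbons, giving the skipped diene whose ring holds the future C2 and C9 carbons cis on the methyl-bearing alkene.

Step 2
Reactants: 2 1-methoxy-4-methylcyclohexa-1,4-diene
Product: 4 methyl (Z)-6,6-dimethoxy-4-methylhex-3-enoate, via methyl (Z)-4-methyl-6-oxohex-3-enoate 3 (not isolated)
Conditions: O3 (1.0 equiv), CH2Cl2, −78 °C; Me2S; then HC(OMe)3, TsOH·H2O (cat.), rt
Reagents that add atoms: ozone O=[O+][O-]; trimethyl orthoformate COC(OC)OC
Why: In this chemoselective ozonolysis the enol-ether alkene is far more electron-rich than the trisubstituted alkene, so one equivalent of ozone cleaves only it to the ester (future C3) and the aldehyde (future C8), the aldehyde is acetalised in the same flask, and the Z geometry is inherited from the ring.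

Step 3
Reactants: 4 methyl (Z)-6,6-dimethoxy-4-methylhex-3-enoate
Product: 5 (Z)-6,6-dimethoxy-4-methylhex-3-enal (C3 aldehyde, C8 acetal)
Conditions: i-Bu2AlH (1.05 equiv), CH2Cl2, −78 °C; aq. potassium sodium tartrate
Reagents that add atoms: none
Why: Partial ester reduction works because the aluminium hemiacetal is stable at −78 °C and collapses to the aldehyde only on work-up, while the acetal and the Z alkene are untouched and no stereocentre is formed.

Step 4
Reactants: 6 tert-butyldimethyl(prop-2-yn-1-yloxy)silane; 7 acrolein
Product: 8 (S)-6-[(tert-butyldimethylsilyl)oxy]hex-1-en-4-yn-3-ol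
Conditions: Me2Zn, (R,R)-ProPhenol (10 mol %), Ph3P=O (20 mol %), toluene, 0 °C
Reagents that add atoms: none
Why: In this catalytic asymmetric alkynylation the dinuclear zinc–ProPhenol complex binds enal and zinc acetylide side by side and delivers the alkynyl group to one aldehyde face, which sets C6 (S here, R in the target only because CIP priorities change).

Step 5
Reactants: 8 (S)-6-[(tert-butyldimethylsilyl)oxy]hex-1-en-4-yn-3-ol
Product: 10 (3S,4Z)-6-[(tert-butyldimethylsilyl)oxy]-5-iodohexa-1,4-dien-3-ol, via cyclic sodium alkenylalanate 9 (not isolated)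
Conditions: NaAlH2(OCH2CH2OMe)2 (1.1 equiv), THF, 0 °C; then I2, −78 °C
Reagents that add atoms: iodine II
Why: In this hydroxyl-directed trans-hydroalumination/iodinolysis the C6 alkoxide delivers hydride to C5 and holds aluminium on C4 cis to C6 in a five-membered chelate, so iodinolysis with retention gives only the Z iodoalkene that later places C3 cis to C6 (4Z).

Step 6
Reactants: 11 2-(bromomethyl)acrylic acid
Product: 12 2-(acetoxymethyl)acrylic acid
Conditions: KOAc (3 equiv), AcOH, 60 °C
Reagents that add atoms: potassium acetate CC(=O)[O-].[K+]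
Why: This is an SN2 (or degenerate SN2′) displacement of an activated allylic bromide by excess acetate, exchanging a leaving group that divalent chromium would reduce for one that it leaves alone.

Step 7
Reactants: 10 (3S,4Z)-iododienol; 12 2-(acetoxymethyl)acrylic acid
Product: 13 (3S,4Z)-6-[(tert-butyldimethylsilyl)oxy]-5-iodohexa-1,4-dien-3-yl 2-(acetoxymethyl)acrylate
Conditions: DCC, DMAP (5 mol %), CH2Cl2, 0 °C
Reagents that add atoms: none
Why: Steglich esterification of the only hydroxyl group proceeds under near-neutral conditions, and C6 is not touched because the C–O bond stays intact.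

Step 8
Reactants: 13 dienyl 2-(acetoxymethyl)acrylate
Product: 14 {(5S)-5-[(Z)-3-[(tert-butyldimethylsilyl)oxy]-2-iodoprop-1-en-1-yl]-2-oxo-2,5-dihydrofuran-3-yl}methyl acetate
Conditions: second-generation Grubbs catalyst (5 mol %), CH2Cl2, 40 °C
Reagents that add atoms: none
Why: In this ring-closing metathesis the catalyst loads on the only terminal vinyl group and closes the five-membered ring onto the 1,1-disubstituted acrylate, while the trisubstituted iodoalkene is inert and C6 is unchanged.

Step 9
Reactants: 14 iodoalkenyl butenolide; 5 (Z)-6,6-dimethoxy-4-methylhex-3-enal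
Product: 15 {(5R)-5-[(1Z,3S,5Z)-2-{[(tert-butyldimethylsilyl)oxy]methyl}-3-hydroxy-8,8-dimethoxy-6-methylocta-1,5-dien-1-yl]-2-oxo-2,5-dihydrofuran-3-yl}methyl acetate
Conditions: CrCl2 (4 equiv), (R)-N-[2-(4-isopropyl-4,5-dihydrooxazol-2-yl)-6-methylphenyl]methanesulfonamide (4.4 equiv), Et3N (4.4 equiv), NiCl2 (5 mol %), THF, rt
Reagents that add atoms: none
Why: In this Nozaki–Hiyama–Kishi coupling zerovalent nickel inserts into the C(sp2)–I bond far faster than into the allylic acetate, the alkenylchromium formed with retention of the Z geometry adds only to the aldehyde, and the chiral sulfonamide on chromium selects the aldehyde face to set C3 as S.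

Step 10
Reactants: 15 C3 allylic alcohol
Product: 16 the corresponding (3S)-acetate (C3-OAc, C13-OAc, C15-OTBS, C8 dimethyl acetal)
Conditions: Ac2O, pyridine, DMAP (cat.), CH2Cl2, 0 °C
Reagents that add atoms: acetic anhydride CC(=O)OC(C)=O
Why: Acylation of the single free hydroxyl group occurs with retention at C3, and the weak base does not deprotonate C6 of the butenolide.

Step 11
Reactants: 16 acetal diacetate
Product: 17 seco-aldehyde (C8 aldehyde, 3-(acetoxymethyl)butenolide, 3S-OAc, 4Z, 1(10)Z, 6R)
Conditions: SiO2, 10 % aq. oxalic acid, CH2Cl2, rt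
Reagents that add atoms: water O
Why: Mild heterogeneous acetal hydrolysis releases the β,γ-unsaturated aldehyde without moving the Z alkene into conjugation and leaves the TBS ether, both acetates and the lactone intact.

Step 12 (key step)
Reactants: 17 seco-aldehyde
Product: 19 (1(10)Z,4Z)-3β-acetoxy-15-[(tert-butyldimethylsilyl)oxy]-8α-hydroxygermacra-1(10),4,11(13)-trien-12,6α-olide (3S,6R,7R,8S), via allylindium homoenolate equivalent 18 (not isolated)
Conditions: Pd(PPh3)4 (10 mol %), InI (2 equiv), THF, 1 mM, addition of 17 over 12 h, rt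
Reagents that add atoms: none
Why: Proposed new method: zerovalent palladium ionises the primary, acceptor-activated allylic acetate faster than the hindered secondary C3 acetate, and monovalent indium reduces the π-allylpalladium to allylindium 18, in which the normally electrophilic butenolide β-carbon C7 is a homoenolate-type nucleophile; γ-selective SE2′ addition of C7 to the equally electrophilic C8 aldehyde carbon through a closed chair (Zimmerman–Traxler) transition state, on the butenolide face anti to the C6 side chain, closes the ten-membered ring and gives the trans-6,7-lactone with its exocyclic methylene and the 7,8-anti (8α) alcohol; the closest known reaction types are the intermolecular palladium/indium umpolung allylation of aldehydes with allylic acetates, Barbier additions of 3-(bromomethyl)butenolides and allylative Nozaki–Hiyama–Kishi macrocyclisations, all of which proceed with allylic transposition.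

Step 13
Reactants: 19 8α-alcohol; 20 angelic acid [(Z)-2-methylbut-2-enoic acid]
Product: 21 (1(10)Z,4Z)-3β-acetoxy-8β-angeloyloxy-15-[(tert-butyldimethylsilyl)oxy]germacra-1(10),4,11(13)-trien-12,6α-olide (3S,6R,7R,8R)
Conditions: PPh3, DIAD (premixed), toluene, 0 °C to rt
Reagents that add atoms: none
Why: In this Mitsunobu esterification the alcohol is activated and displaced by angelate in an SN2 step, so C8 is inverted from α to β and acylated in one operation, and since the acid is never activated as an acyl donor its Z alkene cannot isomerise to tiglate.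

Step 14
Reactants: 21 trienolide diester
Product: 22 1β,10β-epoxide of 21 (1R,3S,6R,7R,8R,10S), C15-OTBS
Conditions: dimethyldioxirane (1.1 equiv), acetone–CH2Cl2, −20 °C
Reagents that add atoms: dimethyldioxirane CC1(C)OO1
Why: Dioxirane epoxidation attacks only C1=C10, because every other alkene is conjugated to a carbonyl or flanked by three allylic C–O bonds; the syn-stereospecific transfer turns the Z alkene into the cis-oxirane, and oxygen is expected to arrive on the outer face of the alkene in the conformer that keeps the C3 and C8 esters pseudo-equatorial, which is the β face (1R,10S).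

Step 15
Reactants: 22 epoxide TBS ether
Product: 23 target, (1R,3S,4Z,6R,7R,8R,10S)-3-acetoxy-8-angeloyloxy-1,10-epoxy-15-hydroxygermacra-4,11(13)-dien-12,6-olide
Conditions: HF·pyridine, pyridine, THF, 0 °C
Reagents that add atoms: none
Why: Buffered fluoride desilylation of the primary allylic silyl ether stays slightly acidic, so there is no O3-to-O15 acetyl migration or Michael addition, and it is mild enough for the trisubstituted epoxide, so no stereocentre is affected.

## Compound list
1 | 4-methylanisole | COc1ccc(C)cc1 | starting material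
2 | 1-methoxy-4-methylcyclohexa-1,4-diene | COC1=CCC(C)=CC1 | intermediate
3 | methyl (Z)-4-methyl-6-oxohex-3-enoate (not isolated) | COC(=O)C/C=C(/C)CC=O | intermediate
4 | methyl (Z)-6,6-dimethoxy-4-methylhex-3-enoate | COC(=O)C/C=C(/C)CC(OC)OC | intermediate
5 | (Z)-6,6-dimethoxy-4-methylhex-3-enal | O=CC/C=C(/C)CC(OC)OC | intermediate
6 | tert-butyldimethyl(prop-2-yn-1-yloxy)silane | C#CCO[Si](C)(C)C(C)(C)C | starting material
7 | acrolein | C=CC=O | starting material
8 | (S)-6-[(tert-butyldimethylsilyl)oxy]hex-1-en-4-yn-3-ol | C=C[C@H](O)C#CCO[Si](C)(C)C(C)(C)C | intermediate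
9 | cyclic sodium alkenylalanate, Al on C4 and O6 (not isolated) | C=C[C@H]1C=C(CO[Si](C)(C)C(C)(C)C)[Al-](OCCOC)(OCCOC)O1.[Na+] | intermediate
10 | (3S,4Z)-6-[(tert-butyldimethylsilyl)oxy]-5-iodohexa-1,4-dien-3-ol | C=C[C@H](O)/C=C(/CO[Si](C)(C)C(C)(C)C)I | intermediate
11 | 2-(bromomethyl)acrylic acid | C=C(CBr)C(=O)O | starting material
12 | 2-(acetoxymethyl)acrylic acid | C=C(COC(C)=O)C(=O)O | intermediate
13 | (3S,4Z)-6-(TBSO)-5-iodohexa-1,4-dien-3-yl 2-(acetoxymethyl)acrylate | C=C[C@H](OC(=O)C(=C)COC(C)=O)/C=C(/CO[Si](C)(C)C(C)(C)C)I | intermediate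
14 | (5S)-3-(acetoxymethyl)-5-[(Z)-3-(TBSO)-2-iodoprop-1-enyl]furan-2(5H)-one | O=C1O[C@H](/C=C(/CO[Si](C)(C)C(C)(C)C)I)C=C1COC(C)=O | intermediate
15 | coupled (3S)-alcohol, C8 dimethyl acetal, 6R, 4Z, 1(10)Z | O=C1O[C@H](/C=C(/CO[Si](C)(C)C(C)(C)C)[C@@H](O)C/C=C(/C)CC(OC)OC)C=C1COC(C)=O | intermediate
16 | (3S)-acetate of 15 | O=C1O[C@H](/C=C(/CO[Si](C)(C)C(C)(C)C)[C@@H](OC(C)=O)C/C=C(/C)CC(OC)OC)C=C1COC(C)=O | intermediate
17 | seco-aldehyde (C8 CHO) | O=C1O[C@H](/C=C(/CO[Si](C)(C)C(C)(C)C)[C@@H](OC(C)=O)C/C=C(/C)CC=O)C=C1COC(C)=O | intermediate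
18 | allylindium homoenolate equivalent, In on C13 (not isolated) | O=C1O[C@H](/C=C(/CO[Si](C)(C)C(C)(C)C)[C@@H](OC(C)=O)C/C=C(/C)CC=O)C=C1C[In](I)OC(C)=O | intermediate
19 | ten-membered 8α-alcohol (3S,6R,7R,8S) | C=C1C(=O)O[C@@H]2/C=C(/CO[Si](C)(C)C(C)(C)C)[C@@H](OC(C)=O)C/C=C(/C)C[C@H](O)[C@@H]12 | intermediate
20 | angelic acid | C/C=C(/C)C(=O)O | starting material
21 | 8β-angelate (3S,6R,7R,8R) | C=C1C(=O)O[C@@H]2/C=C(/CO[Si](C)(C)C(C)(C)C)[C@@H](OC(C)=O)C/C=C(/C)C[C@@H](OC(=O)/C(C)=C\C)[C@@H]12 | intermediate
22 | 1β,10β-epoxide, C15-OTBS | C=C1C(=O)O[C@@H]2/C=C(/CO[Si](C)(C)C(C)(C)C)[C@@H](OC(C)=O)C[C@H]3O[C@@]3(C)C[C@@H](OC(=O)/C(C)=C\C)[C@@H]12 | intermediate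
23 | CNP0162483.1 | C=C1C(=O)O[C@@H]2/C=C(/CO)[C@@H](OC(C)=O)C[C@H]3O[C@@]3(C)C[C@@H](OC(=O)/C(C)=C\C)[C@@H]12 | target

## Step count
- Total steps: 15.
- Longest linear sequence: 11 (steps 4, 5, 7, 8, 9, 10, 11, 12, 13, 14, 15).

## Three steps most likely to fail, with fallbacks

**Step 12.** The closure may give oligomers or the twelve-membered α-adduct, or palladium may ionise the C3 acetate.
The fallback sets out from 16 and comes back at 21. It replaces the allylindium made in situ by an isolable allylstannane that is activated through the aldehyde.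
- (Bu3Sn)2 with Pd(PPh3)4 (cat.) in THF exchanges the primary allylic acetate for tin and gives the allylstannane acetal F1.
- Wet silica/oxalic acid unmasks the stannyl seco-aldehyde F2.
- BF3·OEt2 in CH2Cl2 at −78 °C under high dilution triggers an SE2′ macrocyclisation through an open, antiperiplanar transition state. This favours the 7,8-syn product, the 8β-alcohol F3.
- C8 is then already correct, so F3 is esterified with retention (20, 2,4,6-trichlorobenzoyl chloride, Et3N, then DMAP, toluene). The route is rejoined at 21 without step 13.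

**Step 13.** SN2 at a hindered ring carbinol competes with elimination towards C9.
The fallback sets out from 19 and comes back at 21. It inverts C8 by redox instead of displacement.
- Dess–Martin periodinane (CH2Cl2, 0 °C) gives the C8 ketone F4.
- (S)-2-methyl-CBS-oxazaborolidine with catecholborane at −78 °C delivers hydride to the α face under reagent control. This treats C7 as the large and C9 as the small substituent, spares the α-methylene lactone, and gives the 8β-alcohol F3.
- F3 is acylated with 20 under the mixed-anhydride conditions above to give 21.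

**Step 14.** Oxygen may arrive on the wrong face of C1=C10.
The fallback sets out from 21 and comes back at 22. It puts the oxygen on the face opposite to the one that electrophiles reach.
- NBS in aqueous DME forms the bromonium ion on the accessible face, and water opens it at the tertiary C10 from the other side. This gives the 1α-bromo-10β-hydroxy bromohydrin F5.
- Ag2O in DME closes the ring by intramolecular SN2 at C1 with inversion, giving the 1β,10β-oxirane 22.

## Further compounds
F1 | step 12 | allylstannane acetal (C13-SnBu3, C8 dimethyl acetal) | O=C1O[C@H](/C=C(/CO[Si](C)(C)C(C)(C)C)[C@@H](OC(C)=O)C/C=C(/C)CC(OC)OC)C=C1C[Sn](CCCC)(CCCC)CCCC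
F2 | step 12 | stannyl seco-aldehyde (C13-SnBu3, C8 CHO) | O=C1O[C@H](/C=C(/CO[Si](C)(C)C(C)(C)C)[C@@H](OC(C)=O)C/C=C(/C)CC=O)C=C1C[Sn](CCCC)(CCCC)CCCC
F3 | step 12 | ten-membered 8β-alcohol (3S,6R,7R,8R) | C=C1C(=O)O[C@@H]2/C=C(/CO[Si](C)(C)C(C)(C)C)[C@@H](OC(C)=O)C/C=C(/C)C[C@@H](O)[C@@H]12
F4 | step 13 | ten-membered C8 ketone | C=C1C(=O)O[C@@H]2/C=C(/CO[Si](C)(C)C(C)(C)C)[C@@H](OC(C)=O)C/C=C(/C)CC(=O)[C@@H]12
F5 | step 14 | 1α-bromo-10β-hydroxy bromohydrin of 21 | C=C1C(=O)O[C@@H]2/C=C(/CO[Si](C)(C)C(C)(C)C)[C@@H](OC(C)=O)C[C@H](Br)[C@](O)(C)C[C@@H](OC(=O)/C(C)=C\C)[C@@H]12
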